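**Strategy**

The cyclohexenone ring (C1 carbonyl, C2 vinylic CH, C3 bearing nonadecyl, C4–C6 methylenes) is cut at C1–C2 and C5–C6 into a four-carbon diene, 2-nonadecylbuta-1,3-diene (C2–C5), and a two-carbon ketene equivalent, ethynylboronic acid pinacol ester (C1, C6). A cobalt-catalysed [4+2] cycloaddition under pyridine–imine ligand control forms both bonds at once and exploits the 1,3 relationship of C1 and C3 in the ring, an orientation that thermal Diels–Alder reactions of 2-alkyl dienes do not deliver. The precursor pair is thus an unactivated diene and a boryl alkyne; the cycloadduct carries the ketone as a C–B bond, and oxidation with acid-mediated alkene migration gives the enone.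

Key step: step 2

Remark on the chemistry: the target has no stereocentre and no stereodefined alkene, so no stereochemical control is needed; chloroprene is taken as the commercial stabilised solution, and the pyridine–imine ligand (condensation product of pyridine-2-carbaldehyde and 2,4,6-trimethylaniline) is treated as a catalyst component.

**Route**

Step 1
Reactants: 1 1-bromononadecane; 2 chloroprene (2-chlorobuta-1,3-diene)
Product: 4 2-nonadecylbuta-1,3-diene, via nonadecylmagnesium bromide 3 (not isolated)
Conditions: Mg, THF, 45 °C; then 2 (1.3 equiv), NiCl2(dppp) (1 mol %), THF, 0 °C to rt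
Reagents that add atoms: none
Why: Kumada–Tamao–Corriu coupling of a primary alkyl Grignard reagent with a vinylic chloride, in which the chelating dppp ligand on nickel should make reductive elimination faster than β-hydride elimination and the C–Cl bond of 2 is the only site for oxidative addition.

Step 2
Reactants: 4 2-nonadecylbuta-1,3-diene; 5 ethynylboronic acid pinacol ester (2-ethynyl-4,4,5,5-tetramethyl-1,3,2-dioxaborolane)
Product: 6 2-(5-nonadecylcyclohexa-1,4-dien-1-yl)-4,4,5,5-tetramethyl-1,3,2-dioxaborolane
Conditions: CoBr2 (10 mol %), N-(2,4,6-trimethylphenyl)-1-(pyridin-2-yl)methanimine (10 mol %), Zn powder, ZnI2, Fe powder (20 mol % each), CH2Cl2, rt, slow addition of 5 (1.2 equiv)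
Reagents that add atoms: none
Why: Zinc reduces CoBr2 to a monovalent cobalt species from which ZnI2 abstracts halide; the cationic low-valent cobalt centre binds the s-cis diene 4 and alkyne 5, oxidative cyclisation makes the first C–C bond and gives an allyl–vinyl cobaltacycle, and reductive elimination makes the second and releases the cyclohexa-1,4-diene. The closest known reaction type is the cobalt-catalysed neutral [4+2] cycloaddition of unactivated 1,3-dienes with alkynes, alkynyl boronic esters included, in which pyridine–imine ligands give the 1,3-substituted cyclohexadiene and bisphosphine ligands the 1,4-isomer. The six-membered ring is closed intermolecularly in the [4+2] mode, the two new sigma bonds joining the diene termini C2 and C5 to the alkyne carbons C1 and C6. No stereocentre is formed. The step needs regioselectivity (boron-bearing C1 bonded to C2, the terminus next to the alkylated C3) and chemoselectivity over alkyne cyclotrimerisation; the first should follow from each partner carrying a single substituent that the bulky N-aryl imine arm of the ligand sorts in the cobaltacycle, the second from slow addition of 5 to the diene. The unactivated diene–alkyne pair has no thermal background cycloaddition that could erode the orientation.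

Step 3
Reactants: 6 2-(5-nonadecylcyclohexa-1,4-dien-1-yl)-4,4,5,5-tetramethyl-1,3,2-dioxaborolane
Product: 9 3-nonadecylcyclohex-2-en-1-one, via 5-nonadecylcyclohexa-1,4-dien-1-ol 7 (not isolated), via 3-nonadecylcyclohex-3-en-1-one 8 (not isolated)
Conditions: 30% aq. H2O2, pH 7 phosphate buffer, THF, 0 °C to rt; aq. Na2SO3 quench; then 2 M HCl, THF, rt
Reagents that add atoms: hydrogen peroxide, OO
Why: Boronate oxidation (peroxide adds to boron, the alkenyl carbon C1 migrates from boron to oxygen, hydrolysis) should free enol 7, which tautomerises to the β,γ-enone 8, and acid-catalysed isomerisation through the dienol should then move the C3=C4 bond to the conjugated, thermodynamically preferred C2=C3 position.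

**Compound list**

1 | 1-bromononadecane | CCCCCCCCCCCCCCCCCCCBr | starting material
2 | chloroprene (2-chlorobuta-1,3-diene) | C=CC(Cl)=C | starting material
3 | nonadecylmagnesium bromide | CCCCCCCCCCCCCCCCCCC[Mg]Br | intermediate
4 | 2-nonadecylbuta-1,3-diene | CCCCCCCCCCCCCCCCCCCC(=C)C=C | intermediate
5 | ethynylboronic acid pinacol ester (2-ethynyl-4,4,5,5-tetramethyl-1,3,2-dioxaborolane) | C#CB1OC(C)(C)C(C)(C)O1 | starting material
6 | 2-(5-nonadecylcyclohexa-1,4-dien-1-yl)-4,4,5,5-tetramethyl-1,3,2-dioxaborolane | CCCCCCCCCCCCCCCCCCCC1=CCC=C(B2OC(C)(C)C(C)(C)O2)C1 | intermediate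
7 | 5-nonadecylcyclohexa-1,4-dien-1-ol | CCCCCCCCCCCCCCCCCCCC1=CCC=C(O)C1 | intermediate
8 | 3-nonadecylcyclohex-3-en-1-one | CCCCCCCCCCCCCCCCCCCC1=CCCC(=O)C1 | intermediate
9 | 3-nonadecylcyclohex-2-en-1-one | CCCCCCCCCCCCCCCCCCCC1=CC(=O)CCC1 | target

**Step count**

Total steps: 3. Longest linear sequence: 3 steps (1 → 4 → 6 → 9).

**Steps most likely to fail**

Step 2. What may go wrong: leakage of the regiochemistry toward the 1,4-oriented cycloadduct, cyclotrimerisation of the terminal alkyne at cobalt, or protodeboronation on the Lewis-acidic zinc salts. Fallback: the cycloaddition is given up and the chain is attached to a preformed ring by the Stork–Danheiser enone transposition. It sets out from 1-bromononadecane 1, converted as in step 1 into Grignard reagent 3. This adds 1,2 to commercial 3-ethoxycyclohex-2-en-1-one (THF, 0 °C) to give, after protonation, 3-ethoxy-1-nonadecylcyclohex-2-en-1-ol F1, which is not isolated. Work-up with aqueous HCl hydrolyses the enol ether and dehydrates the tertiary alcohol, and the route is rejoined at target 9. This path is secure but no longer builds the ring.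

Step 3. What may go wrong: loss of material by aromatisation of the doubly allylic diene system in air or under the oxidant, nucleophilic epoxidation of the enone if conjugation sets in while peroxide is still present, and incomplete migration of the double bond. Fallback: the aromatisation is made deliberate and the enone is regained by Birch reduction. It sets out from 6: DDQ (benzene, rt) should give 2-(3-nonadecylphenyl)-4,4,5,5-tetramethyl-1,3,2-dioxaborolane F2. Oxidation with H2O2 and NaOH (THF, 0 °C) should give 3-nonadecylphenol F3, and MeI with K2CO3 (acetone, reflux) should give 1-methoxy-3-nonadecylbenzene F4. Reduction with Li in NH3, t-BuOH and THF at −78 °C should give 1-methoxy-5-nonadecylcyclohexa-1,4-diene F5. Its hydrolysis with 2 M HCl in THF passes through 8 and rejoins the route at 9.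

Step 1. What may go wrong: β-hydride elimination or homocoupling of the long-chain Grignard reagent at nickel, and polymerisation or Diels–Alder dimerisation of chloroprene and of the product diene. Fallback: the diene is built by enyne metathesis instead of cross-coupling. It sets out from 1: lithium acetylide–ethylenediamine complex (DMSO, rt) should give henicos-1-yne F6 by SN2 alkynylation. Cross enyne metathesis with ethylene (1 atm, second-generation Grubbs catalyst, toluene, 80 °C) should then deliver the 2-substituted diene, and the route is rejoined at 4.

**Further compounds**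

F1 | step 2 | 3-ethoxy-1-nonadecylcyclohex-2-en-1-ol | CCCCCCCCCCCCCCCCCCCC1(O)C=C(OCC)CCC1
F2 | step 3 | 2-(3-nonadecylphenyl)-4,4,5,5-tetramethyl-1,3,2-dioxaborolane | CCCCCCCCCCCCCCCCCCCc1cccc(B2OC(C)(C)C(C)(C)O2)c1
F3 | step 3 | 3-nonadecylphenol | CCCCCCCCCCCCCCCCCCCc1cccc(O)c1
F4 | step 3 | 1-methoxy-3-nonadecylbenzene | CCCCCCCCCCCCCCCCCCCc1cccc(OC)c1
F5 | step 3 | 1-methoxy-5-nonadecylcyclohexa-1,4-diene | CCCCCCCCCCCCCCCCCCCC1=CCC=C(OC)C1
F6 | step 1 | henicos-1-yne | CCCCCCCCCCCCCCCCCCCC#C
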